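The leftover is the electrophile still there at the last reading, 50.0 min: 15.2 % at 0.12 M in the south-west run and 6.6 % at 0.50 M in the north-west run.

| flask | electrophile | nucleophile | free base | remark | time |
|---|---|---|---|---|---|
| south-west | 0.12 M | 1.8 equiv | 0.30 equiv (fed, over 2.5 min) | run made earlier |  |
| north-west | 0.50 M | 1.8 equiv | 0.30 equiv (fed, over 2.5 min) | run made earlier |  |
| flask | 0.25 M | 1.80 equiv | 0.300 equiv (fed, over 2.5 min) |  | 1.0 h |

| run | time / min | electrophile / % | target / % |
|---|---|---|---|
| south-west | 6.00 | 46.1 | 16.6 |
| south-west | 15.0 | 24.2 | 21.9 |
| south-west | 20.0 | 20.7 | 24.5 |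
| south-west | 30.0 | 17.3 | 26.3 |
| south-west | 40.0 | 15.4 | 29.7 |
| south-west | 50.0 | 15.2 | 32.0 |
| north-west | 6.00 | 26.2 | 39.1 |
| north-west | 15.0 | 10.9 | 41.8 |
| north-west | 20.0 | 9.2 | 42.6 |
| north-west | 30.0 | 7.9 | 44.6 |
| north-west | 40.0 | 7.7 | 46.2 |
| north-west | 50.0 | 6.6 | 48.0 |

(scatter of a reading: 0.3 percentage points)

- part of the electrophile that has reacted at 1.0 h
- share of the unused nucleophile that is free and not bound as protonated nucleophile, at 1.0 h

The flask lies between these runs at equal equivalents, and two people read it differently.

The first draws a straight line through the leftover against molarity. That gives 12.3 % for the flask.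

The second objects. That line reaches nothing at 0.792 M, and a leftover cannot go below nothing. So she takes logarithms and gets 0.585. This is the leftover exponent, a log-log slope: the fall in the logarithm of the leftover per unit rise in the logarithm of molarity, at fixed equivalents and fixed time. It gives 9.90 % left, so 90.1 % reacted.

Both figures are for 50.0 min, short of the asked time. I side with the second person. The first keeps his ground at the two runs themselves, where line and power meet. The runs show nothing of the bound nucleophile, so the free share stays a guess.

The forecast takes the power side and carries it on to the asked time, with 90.5 % reacted and 60 % free, and says of the free share that “The runs cannot separate these cases”.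

The flask gives 90.5 % reacted and 40.3 % free.

    electrophile + nucleophile ⇌ acid set free + target (K = 12.0, k = 0.250 /M/min)
    nucleophile + acid set free ⇌ protonated nucleophile, settled at all times (K = 10000 /M)
    acid set free + free base ⇌ salt of the base (K = 470 /M, k = 1.70 /M/min)
    target ⇌ isomer of the product (K = 0.600, k = 0.0690 /min)
    electrophile ⇌ dormant form (K = 2.00, k = 0.100 /min)

At 1.00 h the flask holds 9.48 % electrophile and 0.168 M protonated nucleophile. Stepping this flask up to 0.954 M at the same equivalents, the exponent gives a fall in leftover of 5.1 percentage points. The computed answer there has moved by 5 points.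

Now take the neighbour charged with 0.450 equiv nucleophile, a quarter of the recipe, with the other charges held. The exponent was read at fixed equivalents, so on the nucleophile charge it is a borrowed rule, and it gives 21.3 % left. The computed flask holds 26.0 %, so 74.0 % has reacted.

The earlier runs and the new flask were generated by integration for substances that don't exist; scatter was added.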